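**Retrosynthetic overview**

1. Target 20 ← hexaacetate 19 (global deacetylation) ← Diels–Alder union of chalcone 9 (dienophile) and flavanone diene 16, which forms the C6''–C5'' and C3''–C4'' bonds and the three contiguous stereocentres of the cyclohexene in one operation.
2. Enabling feature: the cyclohexene ring C1''(CH3)=C2''H–C3''H–C4''H–C5''H–C6''H2 is a 4-acylcyclohexene. Its 4''-aroyl group carries an ortho hydroxyl (a boron-chelating 2'-hydroxy ketone), its 4'',5''-trans pair maps onto an E-chalcone, and its 3'',4''-cis pair maps onto an endo transition state.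
3. Both halves are one chalcone, as in the presumed biosynthesis. Chalcone 7 (aldol of 4 and 6) gives 9 by protecting-group exchange. The same 7 gives 16 by oxa-Michael closure of the flavanone pyranone ring, kinetic resolution, and oxidation of the prenyl group to the 3-methylbutadienyl group.
4. Ring order: pyranone ring of the flavanone (step 8), then the cyclohexene (step 14). All benzene rings are bought; the prenyl group enters by Stille coupling on iodinated 2,4-dihydroxyacetophenone.

Key step: step 14

Remark on locants: flavanone numbered O1, C2–C8a. Cyclohexene: C1'' (methyl-bearing), C2'', C3'' (bears flavanone C8), C4'' (bears the aroyl group), C5'' (bears the 2,4-dihydroxyphenyl group), C6'' (CH2).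

Assumption: (R)-VANOL in step 14 is taken to give the (3''S,4''R,5''S) adduct, and the (R,R) catalyst in step 11 is taken to leave the (2S)-flavanone; if the first runs show the opposite sense, the antipodal ligand is used and nothing else changes.

**Route**

Step 1
Reactants: 1 2,4-dihydroxyacetophenone
Product: 2 1-(2,4-dihydroxy-3-iodophenyl)ethanone
Conditions: I2, HIO3, EtOH/H2O, rt
Reagents that add atoms: iodine, II; iodic acid, O[I](=O)=O
Why: Electrophilic aromatic iodination (iodic acid re-oxidises iodide, so all iodine is used) should go to C3, the position ortho to both hydroxyls and the most activated one of the ring.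

Step 2
Reactants: 2 1-(2,4-dihydroxy-3-iodophenyl)ethanone
Product: 3 1-[2-hydroxy-3-iodo-4-(methoxymethoxy)phenyl]ethanone
Conditions: MOMCl, K2CO3, acetone, rt
Reagents that add atoms: chloromethyl methyl ether, COCCl
Why: Williamson-type O-alkylation should take only the 4-OH, because the 2-OH is held in a hydrogen bond to the acetyl carbonyl and is much less nucleophilic.

Step 3
Reactants: 3 1-[2-hydroxy-3-iodo-4-(methoxymethoxy)phenyl]ethanone
Product: 4 1-[2-hydroxy-4-(methoxymethoxy)-3-(3-methylbut-2-en-1-yl)phenyl]ethanone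
Conditions: Bu3SnCH2CH=CMe2, Pd(PPh3)4 (cat.), DMF, 90 °C
Reagents that add atoms: tributyl(3-methylbut-2-en-1-yl)stannane, CCCC[Sn](CCCC)(CCCC)CC=C(C)C
Why: Stille coupling (oxidative addition of zerovalent palladium into the C–I bond, allyl transfer from tin at the tin-bearing carbon, reductive elimination) should give the linear prenyl arene at the position fixed by the iodide.

Step 4
Reactants: 5 2,4-dihydroxybenzaldehyde
Product: 6 2,4-bis(methoxymethoxy)benzaldehyde
Conditions: MOMCl (excess), K2CO3, acetone, reflux
Reagents that add atoms: chloromethyl methyl ether, COCCl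
Why: Exhaustive O-alkylation under forcing carbonate conditions should protect both phenols, including the chelated 2-OH, as base-stable acetals for the aldol step.

Step 5
Reactants: 4 1-[2-hydroxy-4-(methoxymethoxy)-3-(3-methylbut-2-en-1-yl)phenyl]ethanone; 6 2,4-bis(methoxymethoxy)benzaldehyde
Product: 7 (E)-3-[2,4-bis(methoxymethoxy)phenyl]-1-[2-hydroxy-4-(methoxymethoxy)-3-(3-methylbut-2-en-1-yl)phenyl]prop-2-en-1-one
Conditions: KOH, EtOH/H2O, rt
Reagents that add atoms: none
Why: Claisen–Schmidt aldol condensation of the methyl ketone with the non-enolisable aldehyde, followed by E1cB dehydration, should give the thermodynamically favoured E-enone; MOM ethers and the prenyl group are inert to hydroxide.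

Step 6
Reactants: 7 tris-MOM chalcone
Product: 8 morachalcone A, (E)-1-[2,4-dihydroxy-3-(3-methylbut-2-en-1-yl)phenyl]-3-(2,4-dihydroxyphenyl)prop-2-en-1-one
Conditions: 3 M HCl (aq), MeOH, rt to 40 °C, dark
Reagents that add atoms: none
Why: Acid-catalysed acetal exchange with methanol should remove the three MOM groups under conditions mild enough to spare the prenyl alkene and the E-enone.

Step 7
Reactants: 8 morachalcone A
Product: 9 morachalcone A 4',2,4-triacetate (2'-OH free), 4-[(E)-3-[4-acetoxy-2-hydroxy-3-(3-methylbut-2-en-1-yl)phenyl]-3-oxoprop-1-en-1-yl]-1,3-phenylene diacetate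
Conditions: Ac2O (3.3 equiv), pyridine, CH2Cl2, 0 °C
Reagents that add atoms: acetic anhydride, CC(=O)OC(C)=O
Why: Acylation should take the three free phenols and leave the 2'-OH, which is chelated to the ketone and is kept free for boron chelation; the acetates also make the enone a better dienophile.

Step 8
Reactants: 7 tris-MOM chalcone
Product: 10 rac-2-[2,4-bis(methoxymethoxy)phenyl]-7-(methoxymethoxy)-8-(3-methylbut-2-en-1-yl)chroman-4-one
Conditions: NaOAc, EtOH, reflux (unreacted 7 recycled)
Reagents that add atoms: none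
Why: Reversible 6-endo-trig intramolecular oxa-Michael addition of the 2'-phenoxide to the enone (chalcone–flavanone isomerisation) should close the pyranone ring; C2 forms as a racemate.

Step 9
Reactants: 10 racemic tris-MOM flavanone
Product: 11 rac-2-(2,4-dihydroxyphenyl)-7-hydroxy-8-(3-methylbut-2-en-1-yl)chroman-4-one
Conditions: 3 M HCl (aq), MeOH, rt to 40 °C
Reagents that add atoms: none
Why: Acid-catalysed acetal exchange should free the three phenols; the acid step is placed on the racemate so that any reversible C2–O ionisation is without consequence.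

Step 10
Reactants: 11 racemic trihydroxyflavanone
Product: 12 rac-4-[7-acetoxy-8-(3-methylbut-2-en-1-yl)-4-oxochroman-2-yl]-1,3-phenylene diacetate
Conditions: Ac2O, pyridine, rt
Reagents that add atoms: acetic anhydride, CC(=O)OC(C)=O
Why: Exhaustive acylation of the three phenols at room temperature should leave the flavanone ring closed and give the protecting-group pattern used in the cycloaddition.

Step 11
Reactants: 12 racemic flavanone triacetate
Product: 13 (2S)-4-[7-acetoxy-8-(3-methylbut-2-en-1-yl)-4-oxochroman-2-yl]-1,3-phenylene diacetate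
Conditions: RhCl(C5Me5)[(R,R)-TsNCHPhCHPhNH2] (cat.), HCO2H/Et3N (5:2), EtOAc, rt, stopped just past half conversion
Reagents that add atoms: none
Why: Noyori–Ikariya-type asymmetric transfer hydrogenation run as a kinetic resolution should reduce the (2R)-ketone to the cis-flavan-4-ol and leave (2S)-13, so C2 is selected by the catalyst; aryl acetates and the prenyl alkene are not touched by the rhodium hydride.

Step 12
Reactants: 13 (2S)-flavanone triacetate
Product: 15 (2S)-4-[7-acetoxy-8-(2-hydroxy-3-methylbut-3-en-1-yl)-4-oxochroman-2-yl]-1,3-phenylene diacetate (both carbinol epimers), via allylic hydroperoxide 14 (not isolated)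
Conditions: O2, tetraphenylporphyrin (cat.), visible light, CH2Cl2, 0 °C; then PPh3
Reagents that add atoms: oxygen, O=O
Why: Schenck ene reaction of singlet oxygen with the trisubstituted prenyl alkene (methyl hydrogen abstracted, oxygen to the CH carbon) followed by phosphine reduction of the O–O bond should give the secondary allylic alcohol; the new carbinol centre is uncontrolled and is destroyed in step 13, and any tertiary regioisomer dehydrates to the same diene.

Step 13
Reactants: 15 (2S)-allylic alcohol
Product: 16 (2S)-4-[7-acetoxy-8-[(1E)-3-methylbuta-1,3-dien-1-yl]-4-oxochroman-2-yl]-1,3-phenylene diacetate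
Conditions: Burgess reagent (MeO2CN(−)SO2N(+)Et3), toluene, 50 °C; used at once
Reagents that add atoms: none
Why: Burgess dehydration (sulfamate ester, then syn-elimination of a benzylic hydrogen, the only β-hydrogen available) should give the conjugated E-diene under neutral conditions that spare the acetates and the C2 centre.

Step 14
Reactants: 9 morachalcone A triacetate; 16 (2S)-flavanone diene
Product: 19 hexaacetate of the target with free 2'-OH (2S,3''S,4''R,5''S), via chalcone borate chelate 17 (not isolated), via adduct borate chelate 18 (not isolated)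
Conditions: 9, B(OPh)3, (R)-VANOL (each slightly above 1 equiv), PhCF3, rt; then 16 (excess), rt; H2O work-up
Reagents that add atoms: none
Why: B(OPh)3 and (R)-VANOL convert the chelating 2'-hydroxy ketone of 9 into the tetracoordinate borate 17, whose LUMO-lowered E-enone undergoes a concerted, asynchronous normal-electron-demand [4+2] cycloaddition with the s-cis diene of 16, the C6''–C5'' bond (unsubstituted diene CH2 terminus to the chalcone β-carbon, the largest HOMO and LUMO coefficients) running ahead of the C3''–C4'' bond. The closest known reaction type is the chiral-borate-promoted Diels–Alder reaction of 2'-hydroxychalcones with 1-aryl-3-methylbuta-1,3-dienes, the laboratory copy of the biosynthetic chalcone/dehydroprenyl cycloaddition of this adduct family. The cyclohexene ring is closed by intermolecular [4+2] annulation, suprafacial on both partners, with the regiochemistry fixed jointly by the 1-aryl and 3-methyl groups of the diene and the acyl group of the dienophile. The C4''/C5'' trans relation is carried over stereospecifically from the E alkene of 9, the C3''/C4'' cis relation follows from the endo transition state (borate-bound aroyl group under the diene), and the absolute sense (3''S,4''R,5''S) is set by the VANOL ligand, which blocks one face of the chelated enone, while the remote C2 centre of 16 is a spectator. The step needs endo over exo and one enone face, which the rigid spiro-borate chelate and the ligand are to secure (the endo/exo ratio is the point most in need of experimental confirmation), and it needs chemoselectivity, which is secured because only 9 carries a free ortho-hydroxy aryl ketone: every phenol of 16 is acetylated and its ketone is not an enone, so boron does not activate 16.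

Step 15
Reactants: 19 adduct hexaacetate
Product: 20 target compound (2S,3''S,4''R,5''S)
Conditions: NH4OAc, MeOH/H2O, rt to 40 °C, Ar
Reagents that add atoms: none
Why: Acetate-buffered, near-neutral methanolysis of the six activated aryl acetates should free all phenols without the base strength needed for retro-oxa-Michael opening at C2 or enolisation at C4''.

**Compound list**

1 | 2,4-dihydroxyacetophenone | CC(=O)c1ccc(O)cc1O | starting material
2 | 1-(2,4-dihydroxy-3-iodophenyl)ethanone | CC(=O)c1ccc(O)c(I)c1O | intermediate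
3 | 1-[2-hydroxy-3-iodo-4-(methoxymethoxy)phenyl]ethanone | CC(=O)c1ccc(OCOC)c(I)c1O | intermediate
4 | 1-[2-hydroxy-4-(methoxymethoxy)-3-(3-methylbut-2-en-1-yl)phenyl]ethanone | CC(=O)c1ccc(OCOC)c(CC=C(C)C)c1O | intermediate
5 | 2,4-dihydroxybenzaldehyde | O=Cc1ccc(O)cc1O | starting material
6 | 2,4-bis(methoxymethoxy)benzaldehyde | COCOc1ccc(C=O)c(OCOC)c1 | intermediate
7 | (E)-3-[2,4-bis(methoxymethoxy)phenyl]-1-[2-hydroxy-4-(methoxymethoxy)-3-(3-methylbut-2-en-1-yl)phenyl]prop-2-en-1-one | COCOc1ccc(/C=C/C(=O)c2ccc(OCOC)c(CC=C(C)C)c2O)c(OCOC)c1 | intermediate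
8 | morachalcone A, (E)-1-[2,4-dihydroxy-3-(3-methylbut-2-en-1-yl)phenyl]-3-(2,4-dihydroxyphenyl)prop-2-en-1-one | CC(C)=CCc1c(O)ccc(C(=O)/C=C/c2ccc(O)cc2O)c1O | intermediate
9 | morachalcone A 4',2,4-triacetate (2'-OH free) | CC(C)=CCc1c(OC(C)=O)ccc(C(=O)/C=C/c2ccc(OC(C)=O)cc2OC(C)=O)c1O | intermediate
10 | rac-2-[2,4-bis(methoxymethoxy)phenyl]-7-(methoxymethoxy)-8-(3-methylbut-2-en-1-yl)chroman-4-one | COCOc1ccc(C2CC(=O)c3ccc(OCOC)c(CC=C(C)C)c3O2)c(OCOC)c1 | intermediate
11 | rac-2-(2,4-dihydroxyphenyl)-7-hydroxy-8-(3-methylbut-2-en-1-yl)chroman-4-one | CC(C)=CCc1c(O)ccc2c1OC(c1ccc(O)cc1O)CC2=O | intermediate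
12 | rac-4-[7-acetoxy-8-(3-methylbut-2-en-1-yl)-4-oxochroman-2-yl]-1,3-phenylene diacetate | CC(C)=CCc1c(OC(C)=O)ccc2c1OC(c1ccc(OC(C)=O)cc1OC(C)=O)CC2=O | intermediate
13 | (2S)-4-[7-acetoxy-8-(3-methylbut-2-en-1-yl)-4-oxochroman-2-yl]-1,3-phenylene diacetate | CC(C)=CCc1c(OC(C)=O)ccc2c1O[C@H](c1ccc(OC(C)=O)cc1OC(C)=O)CC2=O | intermediate
14 | (2S)-4-[7-acetoxy-8-(2-hydroperoxy-3-methylbut-3-en-1-yl)-4-oxochroman-2-yl]-1,3-phenylene diacetate (both epimers at the peroxy carbon) | C=C(C)C(OO)Cc1c(OC(C)=O)ccc2c1O[C@H](c1ccc(OC(C)=O)cc1OC(C)=O)CC2=O | intermediate (not isolated)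
15 | (2S)-4-[7-acetoxy-8-(2-hydroxy-3-methylbut-3-en-1-yl)-4-oxochroman-2-yl]-1,3-phenylene diacetate (both carbinol epimers) | C=C(C)C(O)Cc1c(OC(C)=O)ccc2c1O[C@H](c1ccc(OC(C)=O)cc1OC(C)=O)CC2=O | intermediate
16 | (2S)-4-[7-acetoxy-8-[(1E)-3-methylbuta-1,3-dien-1-yl]-4-oxochroman-2-yl]-1,3-phenylene diacetate | C=C(C)/C=C/c1c(OC(C)=O)ccc2c1O[C@H](c1ccc(OC(C)=O)cc1OC(C)=O)CC2=O | intermediate
17 | spiro-borate chelate of 9 with (R)-VANOL: boron bound to the 2'-phenoxide and carbonyl oxygen of 9 and to both VANOL oxygens (axial R configuration of the ligand not expressible in SMILES) | CC(C)=CCc1c(OC(C)=O)ccc3c1O[B-]4(Oc5c(-c6c(O4)c7ccccc7cc6-c6ccccc6)c(-c6ccccc6)cc6ccccc56)[O+]=C3/C=C/c1ccc(OC(C)=O)cc1OC(C)=O | intermediate (not isolated)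
18 | spiro-borate chelate of adduct 19 with (R)-VANOL (2S,3''S,4''R,5''S; axial R configuration of the ligand not expressible in SMILES) | CC(C)=CCc1c(OC(C)=O)ccc3c1O[B-]4(Oc5c(-c6c(O4)c7ccccc7cc6-c6ccccc6)c(-c6ccccc6)cc6ccccc56)[O+]=C3[C@H]1[C@@H](c2c(OC(C)=O)ccc8c2O[C@H](c2ccc(OC(C)=O)cc2OC(C)=O)CC8=O)C=C(C)C[C@@H]1c1ccc(OC(C)=O)cc1OC(C)=O | intermediate (not isolated)
19 | hexaacetate of the target, all phenols acetylated except the chelated 2'-OH (2S,3''S,4''R,5''S) | CC(C)=CCc1c(OC(C)=O)ccc(C(=O)[C@H]2[C@@H](c3c(OC(C)=O)ccc4c3O[C@H](c3ccc(OC(C)=O)cc3OC(C)=O)CC4=O)C=C(C)C[C@@H]2c2ccc(OC(C)=O)cc2OC(C)=O)c1O | intermediate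
20 | target, (2S)-8-[(1S,5S,6R)-6-[2,4-dihydroxy-3-(3-methylbut-2-en-1-yl)benzoyl]-5-(2,4-dihydroxyphenyl)-3-methylcyclohex-2-en-1-yl]-2-(2,4-dihydroxyphenyl)-7-hydroxychroman-4-one | CC(C)=CCc1c(O)ccc(C(=O)[C@H]2[C@@H](c3c(O)ccc4c3O[C@H](c3ccc(O)cc3O)CC4=O)C=C(C)C[C@@H]2c2ccc(O)cc2O)c1O | target

**Step count and risks**

Total step count: 15. Longest linear sequence: 12 steps (steps 1, 2, 3, 5, 8, 9, 10, 11, 12, 13, 14, 15).

Three steps most likely to fail:

Step 14. The cycloaddition may run with a poor endo/exo ratio or poor facial control by the ligand, or may stall because the diene aryl group is flanked by two ortho substituents. Fallback: setting out from 9 and 16, the two are combined without boron under electron-transfer catalysis by zerovalent silver nanoparticles on SiO2 (made from AgBF4 and Bu4NBH4; CH2Cl2, 50 °C). This is a known, strongly endo-selective Diels–Alder catalysis of 2'-hydroxychalcones. With no chiral ligand, the (2S) centre of 16 makes the two endo adducts diastereomers: 19 and the (2S,3''R,4''S,5''R) endo diastereomer of 19 F1. These should be separable by chromatography, and the route is rejoined at 19.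

Step 12. The photooxygenation may be unselective (competing benzylic hydrogen abstraction, further oxidation of alkene products), or the new alcohol may take up an acetyl group from the neighbouring aryl acetate during work-up. Fallback: the diene is introduced by cross-coupling instead of by oxidation of the prenyl group, and steps 12 and 13 are left out. Setting out from 3 and 6:
- Claisen–Schmidt condensation (KOH, EtOH/H2O, rt) should give (E)-3-[2,4-bis(methoxymethoxy)phenyl]-1-[2-hydroxy-3-iodo-4-(methoxymethoxy)phenyl]prop-2-en-1-one F2.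
- NaOAc in refluxing EtOH should close it to rac-2-[2,4-bis(methoxymethoxy)phenyl]-8-iodo-7-(methoxymethoxy)chroman-4-one F3.
- HCl in MeOH should give rac-2-(2,4-dihydroxyphenyl)-7-hydroxy-8-iodochroman-4-one F4.
- Ac2O/pyridine should give rac-4-(7-acetoxy-8-iodo-4-oxochroman-2-yl)-1,3-phenylene diacetate F5.
- The transfer-hydrogenation kinetic resolution of step 11 should leave (2S)-4-(7-acetoxy-8-iodo-4-oxochroman-2-yl)-1,3-phenylene diacetate F6.
- Hydroboration of 2-methylbut-1-en-3-yne with pinacolborane (ZrHCl(C5H5)2 cat.) should give (E)-4,4,5,5-tetramethyl-2-(3-methylbuta-1,3-dien-1-yl)-1,3,2-dioxaborolane F7.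
- Anhydrous Suzuki–Miyaura coupling of F6 with F7 (PdCl2[1,1'-bis(diphenylphosphino)ferrocene], CsF, dioxane, 70 °C) should give 16, where the route is rejoined.

Step 15. Configuration at C2 may be lost through ring opening of the freed 4'-hydroxyflavanone (retro-oxa-Michael), or the two acetates flanked by ortho substituents may be cleaved incompletely. Fallback: setting out from 19, enzymatic alcoholysis with immobilised Candida antarctica lipase B and n-butanol in tert-butyl methyl ether at 40 °C (acyl-enzyme mechanism, no base present) should give 20 directly.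

**Further compounds**

F1 | step 14 | (2S,3''R,4''S,5''R) endo diastereomer of 19 | CC(C)=CCc1c(OC(C)=O)ccc(C(=O)[C@@H]2[C@H](c3c(OC(C)=O)ccc4c3O[C@H](c3ccc(OC(C)=O)cc3OC(C)=O)CC4=O)C=C(C)C[C@H]2c2ccc(OC(C)=O)cc2OC(C)=O)c1O
F2 | step 12 | (E)-3-[2,4-bis(methoxymethoxy)phenyl]-1-[2-hydroxy-3-iodo-4-(methoxymethoxy)phenyl]prop-2-en-1-one | COCOc1ccc(/C=C/C(=O)c2ccc(OCOC)c(I)c2O)c(OCOC)c1
F3 | step 12 | rac-2-[2,4-bis(methoxymethoxy)phenyl]-8-iodo-7-(methoxymethoxy)chroman-4-one | COCOc1ccc(C2CC(=O)c3ccc(OCOC)c(I)c3O2)c(OCOC)c1
F4 | step 12 | rac-2-(2,4-dihydroxyphenyl)-7-hydroxy-8-iodochroman-4-one | Oc1ccc(C2CC(=O)c3ccc(O)c(I)c3O2)c(O)c1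
F5 | step 12 | rac-4-(7-acetoxy-8-iodo-4-oxochroman-2-yl)-1,3-phenylene diacetate | CC(=O)Oc1ccc(C2CC(=O)c3ccc(OC(C)=O)c(I)c3O2)c(OC(C)=O)c1
F6 | step 12 | (2S)-4-(7-acetoxy-8-iodo-4-oxochroman-2-yl)-1,3-phenylene diacetate | CC(=O)Oc1ccc2c(c1I)O[C@H](c1ccc(OC(C)=O)cc1OC(C)=O)CC2=O
F7 | step 12 | (E)-4,4,5,5-tetramethyl-2-(3-methylbuta-1,3-dien-1-yl)-1,3,2-dioxaborolane | CC(=C)/C=C/B1OC(C)(C)C(C)(C)O1
F0 | step 15 | none | none
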